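## Retrosynthetic overview

1. The target is a cross-conjugated cyclohexa-2,5-dienone. Ring carbonyl C-1 lies between the enone C-2(allyl)=C-3 and the vinylogous ester C-6=C-5(OMe), and the only stereocenter, quaternary C-4 (OMe, arylpropenyl), is γ to C-1 and next to C-5. This makes C-1 an acyl carbon for a C-2 vinyl anion, and C-4 the γ-carbon of a dienolate that can close on C-5.
2. Key disconnection, C-1–C-2 and C-4–C-5 in one flask: a (Z)-vinyllithium (C-2–C-3–C-4 unit, from iodide 9) acylates a three-carbon ketene-acetal Weinreb amide (C-5–C-6–C-1 unit, 13). The resulting trienone closes as a 3-oxidohexatriene under a chiral ammonium cation and loses methoxide.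
3. C-5 enters at the orthoester oxidation level, so the closure leaves exactly one methoxy group there, and the C-4 methoxy group is installed before the ring exists.
4. Fragment 9: aldol condensation, acetylide addition, hydroxyl-directed trans-hydroalumination/iodination, O-methylation. Fragment 13: two steps from 3,3-dichloroacrylic acid.
5. The single carbocycle is formed in the last step; there are no protecting groups.

Key step: step 7

Assumption: the sense of induction of the ion-pair-controlled closure cannot be derived from precedent; of the two pseudo-enantiomeric cinchona salts, the one that furnishes (S)-17 is used.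

## Route

Step 1
Reactants: 1 3,4-dimethoxybenzaldehyde; 2 propanal
Product: 3 (E)-3-(3,4-dimethoxyphenyl)-2-methylprop-2-enal
Conditions: NaOH (aq), MeOH, 0 °C → rt, slow addition of 2
Reagents that add atoms: none
Why: Crossed (Claisen–Schmidt) aldol condensation: the non-enolizable aldehyde 1 takes the enolate of propanal, and dehydration should give the conjugated enal with the favoured (E)-geometry (aryl trans to formyl).

Step 2
Reactants: 3 (E)-3-(3,4-dimethoxyphenyl)-2-methylprop-2-enal; 4 pent-1-en-4-yne
Product: 6 (1E)-1-(3,4-dimethoxyphenyl)-2-methylocta-1,7-dien-4-yn-3-ol (racemic), via lithium pent-4-en-1-yn-1-ide 5 (not isolated)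
Conditions: 4, n-BuLi, THF, −78 °C; then 3, −78 → 0 °C; aq NH4Cl
Reagents that add atoms: none
Why: 1,2-Addition of a lithium acetylide to the enal carbonyl; the carbinol centre is made racemic on purpose because it is erased in step 7.

Step 3
Reactants: 6 (1E)-1-(3,4-dimethoxyphenyl)-2-methylocta-1,7-dien-4-yn-3-ol
Product: 8 (1E,4Z)-1-(3,4-dimethoxyphenyl)-5-iodo-2-methylocta-1,4,7-trien-3-ol (racemic), via cyclic sodium alkoxyvinylalanate 7 (not isolated)
Conditions: NaAlH2(OCH2CH2OMe)2 (Red-Al), THF, 0 °C → rt; then I2, −78 → 0 °C; aq KNaC4H4O6 (tartrate)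
Reagents that add atoms: iodine, II
Why: Hydroxyl-directed trans-hydroalumination of the propargylic alcohol puts hydride on the carbon next to the carbinol and aluminium on the distal carbon in a five-membered alanate, and iodinolysis with retention should give the (Z)-iodide, the geometry that later holds C-1 and C-4 on the same side of C-2=C-3.

Step 4
Reactants: 8 (1E,4Z)-1-(3,4-dimethoxyphenyl)-5-iodo-2-methylocta-1,4,7-trien-3-ol
Product: 9 4-[(1E,4Z)-5-iodo-3-methoxy-2-methylocta-1,4,7-trien-1-yl]-1,2-dimethoxybenzene (racemic)
Conditions: NaH, MeI, THF, 0 °C → rt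
Reagents that add atoms: iodomethane, CI
Why: Williamson etherification installs the C-4 methoxy group before ring closure, so that no tertiary alcohol has to be methylated later and no furan can form from a (Z)-γ-hydroxy enone.

Step 5
Reactants: 10 3,3-dichloroacrylic acid
Product: 12 3,3-dichloro-N-methoxy-N-methylprop-2-enamide, via 3,3-dichloroacryloyl chloride 11 (not isolated)
Conditions: (COCl)2, DMF (cat.), CH2Cl2, 0 °C → rt; then MeNHOMe·HCl, pyridine, 0 °C
Reagents that add atoms: N,O-dimethylhydroxylamine hydrochloride, CNOC.Cl
Why: Acid chloride formation and N-acylation give the Weinreb amide; the vinylic chlorides should survive at 0 °C because acyl substitution is much faster than addition–elimination.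

Step 6
Reactants: 12 3,3-dichloro-N-methoxy-N-methylprop-2-enamide
Product: 13 N,3,3-trimethoxy-N-methylprop-2-enamide
Conditions: NaOMe (2.3 equiv), MeOH, 0 → 40 °C
Reagents that add atoms: sodium methoxide, [Na+].[O-]C
Why: Twofold nucleophilic vinylic substitution (addition–elimination) of the β,β-dichloroacrylamide by methoxide should give the push–pull ketene acetal, which carries C-5 at the orthoester oxidation level.

Step 7
Reactants: 9 4-[(1E,4Z)-5-iodo-3-methoxy-2-methylocta-1,4,7-trien-1-yl]-1,2-dimethoxybenzene; 13 N,3,3-trimethoxy-N-methylprop-2-enamide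
Product: 17 (S)-4-[(E)-1-(3,4-dimethoxyphenyl)prop-1-en-2-yl]-4,5-dimethoxy-2-(prop-2-en-1-yl)cyclohexa-2,5-dien-1-one, via vinyllithium 14 (not isolated), via lithium hemiaminal adduct 15 (not isolated), via trienone 16 (not isolated)
Conditions: t-BuLi (2.05 equiv), Et2O, −78 °C; 13, −78 → −30 °C; AcOH (1.1 equiv), −78 °C → rt; solvent exchange to toluene in the same flask; O-allyl-N-(9-anthracenylmethyl)cinchonidinium or -cinchoninium bromide (10 mol %, whichever gives (S)-17), CsOH·H2O (solid), −40 °C
Reagents that add atoms: none
Why: Proposed new method: iodine–lithium exchange gives the (Z)-vinyllithium 14, which acylates amide 13 at C-1 (C-1–C-2 bond, Weinreb ketone synthesis), and protonolysis releases trienone 16, whose C-4 hydrogen (γ to the carbonyl, doubly allylic, α to methoxy) is removed under solid–liquid phase transfer to give a 3-oxidohexatriene. This closes the six-membered ring by a six-electron disrotatory electrocyclization, equivalent to a 6-endo-trig vinylogous Michael addition of C-4 to the ketene-acetal carbon C-5 (C-4–C-5 bond), and the cyclohexadienolate then expels methoxide (E1cB) to leave the vinylogous ester and the cross-conjugated dienone. The closest known reactions are the oxyanion-accelerated electrocyclization of 3-oxidohexatrienes and the enantioselective anionic six-electron electrocyclizations run under cinchona-derived ammonium ion pairing. The new stereocenter at C-4 is set in the ring closure by the chiral ammonium cation paired with the trienolate, which selects one helical sense of the triene; the racemic centre of 16 is erased on deprotonation, so the step is stereoconvergent. The step needs γ- rather than α-attack and a single site of methoxide loss: the (Z)-geometry carried from 8 holds C-4 next to C-5, the α-alternative would be a four-membered ring, and only C-5 bears a leaving group.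

## Compound list

1 | 3,4-dimethoxybenzaldehyde | COc1ccc(C=O)cc1OC | starting material
2 | propanal | CCC=O | starting material
3 | (E)-3-(3,4-dimethoxyphenyl)-2-methylprop-2-enal | COc1ccc(/C=C(\C)C=O)cc1OC | intermediate
4 | pent-1-en-4-yne | C=CCC#C | starting material
5 | lithium pent-4-en-1-yn-1-ide (not isolated) | [Li]C#CCC=C | intermediate
6 | (1E)-1-(3,4-dimethoxyphenyl)-2-methylocta-1,7-dien-4-yn-3-ol (racemic) | COc1ccc(/C=C(\C)C(O)C#CCC=C)cc1OC | intermediate
7 | cyclic sodium alkoxyvinylalanate from 6, bis(2-methoxyethoxy) ligands (not isolated) | [Na+].COCCO[Al-]1(OCCOC)OC(/C(C)=C/c2ccc(OC)c(OC)c2)C=C1CC=C | intermediate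
8 | (1E,4Z)-1-(3,4-dimethoxyphenyl)-5-iodo-2-methylocta-1,4,7-trien-3-ol (racemic) | COc1ccc(/C=C(\C)C(O)/C=C(\I)CC=C)cc1OC | intermediate
9 | 4-[(1E,4Z)-5-iodo-3-methoxy-2-methylocta-1,4,7-trien-1-yl]-1,2-dimethoxybenzene (racemic) | COc1ccc(/C=C(\C)C(OC)/C=C(\I)CC=C)cc1OC | intermediate
10 | 3,3-dichloroacrylic acid | OC(=O)C=C(Cl)Cl | starting material
11 | 3,3-dichloroacryloyl chloride (not isolated) | ClC(=O)C=C(Cl)Cl | intermediate
12 | 3,3-dichloro-N-methoxy-N-methylprop-2-enamide | CON(C)C(=O)C=C(Cl)Cl | intermediate
13 | N,3,3-trimethoxy-N-methylprop-2-enamide | CON(C)C(=O)C=C(OC)OC | intermediate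
14 | (1E,4E)-configured vinyllithium from 9 (not isolated) | [Li]/C(CC=C)=C\C(OC)/C(C)=C/c1ccc(OC)c(OC)c1 | intermediate
15 | lithium hemiaminal adduct of 14 and 13 (not isolated) | [Li]OC(N(C)OC)(C=C(OC)OC)/C(CC=C)=C\C(OC)/C(C)=C/c1ccc(OC)c(OC)c1 | intermediate
16 | (4Z,7E)-8-(3,4-dimethoxyphenyl)-1,1,6-trimethoxy-7-methyl-4-(prop-2-en-1-yl)octa-1,4,7-trien-3-one (racemic, not isolated) | COC(OC)=CC(=O)/C(CC=C)=C\C(OC)/C(C)=C/c1ccc(OC)c(OC)c1 | intermediate
17 | (S)-4-[(E)-1-(3,4-dimethoxyphenyl)prop-1-en-2-yl]-4,5-dimethoxy-2-(prop-2-en-1-yl)cyclohexa-2,5-dien-1-one | C=CCC1=C[C@](OC)(/C(C)=C/c2ccc(OC)c(OC)c2)C(OC)=CC1=O | target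

## Step count and risks

Total steps: 7. Longest linear sequence: 5 (steps 1, 2, 3, 4, 7).

**Step 7 (key step).** The chiral cation may discriminate poorly between the two helical senses of the trienolate, and lithium salts left in the flask may promote an uncontrolled background closure. Hydroxide may also attack the ketene acetal before the closure takes place. Fallback: from 9 and 13 the acylation is run with an aqueous work-up and trienone 16 is isolated (Weinreb ketone synthesis). It is then closed without chiral control by catalytic NaOMe in MeOH at 0 °C, which is the known alkoxide-induced oxidotriene electrocyclization followed by β-alkoxide loss, and should give the racemic dienone F1. The enantiomers are separated by preparative chromatography on a chiral stationary phase, and the route is rejoined at 17.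

**Step 3.** The hydroalumination may lose regio- or stereocontrol, the alanate may be protonated before iodination, or the basic hydride may isomerize the skipped enyne. Fallback: from 6, trans-hydrosilylation with benzyl(dimethyl)silane and [Cp*Ru(MeCN)3]PF6 (cat.) in acetone at 0 °C should place silicon on the alkyne carbon distal to the hydroxyl and give the (Z)-vinylsilane F2. Iododesilylation with N-iodosuccinimide in hexafluoroisopropanol, with retention, returns to the route at 8.

**Step 2.** n-BuLi may deprotonate the doubly activated methylene of the skipped enyne, which then isomerizes to conjugated allenyl species before it can add. Fallback: from 3, addition of HC≡CMgBr (THF, 0 °C) should give the terminal propargylic alcohol F3. Copper-catalysed allylation of the terminal alkyne (allyl bromide, CuI, K2CO3, NaI, DMF, rt) then returns to the route at 6.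

## Further compounds

F1 | step 7 | racemic 4-[(E)-1-(3,4-dimethoxyphenyl)prop-1-en-2-yl]-4,5-dimethoxy-2-(prop-2-en-1-yl)cyclohexa-2,5-dien-1-one | C=CCC1=CC(OC)(/C(C)=C/c2ccc(OC)c(OC)c2)C(OC)=CC1=O
F2 | step 3 | (1E,4Z)-5-[benzyl(dimethyl)silyl]-1-(3,4-dimethoxyphenyl)-2-methylocta-1,4,7-trien-3-ol (racemic) | COc1ccc(/C=C(\C)C(O)/C=C(\[Si](C)(C)Cc2ccccc2)CC=C)cc1OC
F3 | step 2 | (1E)-1-(3,4-dimethoxyphenyl)-2-methylpent-1-en-4-yn-3-ol (racemic) | COc1ccc(/C=C(\C)C(O)C#C)cc1OC
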